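**Plan**
1. Ring B is numbered C1' (CO2H), C2' (OMe), C3' (O-aroyl), C4' (OH), C5' (H), C6' (propyl); ring A is the 2,4-dihydroxy-6-propylbenzoyl unit.
2. Retrosynthesis: after removal of the benzyl and silyl groups and of the O2'–CH3 bond, ring B is cut at C1'–C2' and C5'–C6'. The oxygen triad C2'/C3'/C4' with C5'–H is the four-carbon chain of a 2-aroyloxy-acetoacetate-derived bis(silyloxy)diene, and C1' (carboxyl) with C6' (propyl) is hex-2-ynoate.
3. The depside ester is then cut at its alkyl O–C bond, giving the ring-A carboxylate and methyl 2-chloroacetoacetate.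
4. Forward: divarinic acid is benzylated and joined to the acetoacetate, two silylations give the diene, and the cycloaddition/aromatization closes ring B, the only ring formed. O2'-methylation, desilylation and hydrogenolysis finish the route.
5. Stereochemistry: the target has no stereogenic element; the transient ones (C2 of 5, alkene geometry of 6 and 7, ketal carbon of 10) are all erased.

Key step: step 7

Remark on the chemistry: the target has no stereocentre, stereogenic axis or configured double bond, so it is one achiral compound and no asymmetric step is needed. The alkene geometries of 6 and 7 are left open in their SMILES because either isomer, or a mixture, converges on the same arene. Compounds 1, 4 and 8 are taken as purchased.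

Step 1
Reactants: 1 2,4-dihydroxy-6-propylbenzoic acid (divarinic acid)
Product: 2 benzyl 2,4-bis(benzyloxy)-6-propylbenzoate
Conditions: BnBr (3.5 equiv), K2CO3, DMF, rt then 60 °C
Reagents that add atoms: benzyl bromide, BrCc1ccccc1
Why: Williamson O-benzylation of both phenols together with SN2 esterification of the carboxylate, a standard exhaustive benzylation in which early ester formation also suppresses decarboxylation of the resorcylic acid.

Step 2
Reactants: 2 benzyl 2,4-bis(benzyloxy)-6-propylbenzoate
Product: 3 2,4-bis(benzyloxy)-6-propylbenzoic acid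
Conditions: KOH, DMSO/H2O, 90 °C; then 1 M HCl, 0 °C
Reagents that add atoms: potassium hydroxide, [K+].[OH-]
Why: Saponification of the benzyl ester, which for this 2,6-disubstituted benzoate needs hot concentrated hydroxide but leaves the aryl benzyl ethers untouched.

Step 3
Reactants: 3 2,4-bis(benzyloxy)-6-propylbenzoic acid; 4 methyl 2-chloro-3-oxobutanoate (methyl 2-chloroacetoacetate, racemic)
Product: 5 1-methoxy-1,3-dioxobutan-2-yl 2,4-bis(benzyloxy)-6-propylbenzoate (racemic)
Conditions: Cs2CO3 (0.5 equiv), DMF, rt; then 4, rt to 40 °C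
Reagents that add atoms: none
Why: SN2 displacement of the doubly carbonyl-activated chloride by the preformed cesium carboxylate (carboxylate O-alkylation), which makes the future depside ester at an unhindered alkyl carbon and so avoids acylation by the hindered acid.

Step 4
Reactants: 5 1-methoxy-1,3-dioxobutan-2-yl 2,4-bis(benzyloxy)-6-propylbenzoate
Product: 6 3-(tert-butyldimethylsilyloxy)-1-methoxy-1-oxobut-2-en-2-yl 2,4-bis(benzyloxy)-6-propylbenzoate
Conditions: TBSOTf, Et3N, CH2Cl2, 0 °C
Reagents that add atoms: tert-butyldimethylsilyl trifluoromethanesulfonate, CC(C)(C)[Si](C)(C)OS(=O)(=O)C(F)(F)F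
Why: Soft enolization of the β-keto ester at its acidic C2–H and O-silylation of the ketone oxygen (silyl enol ether formation), which puts the robust TBS group on the oxygen destined for C4'.

Step 5
Reactants: 6 3-(tert-butyldimethylsilyloxy)-1-methoxy-1-oxobut-2-en-2-yl 2,4-bis(benzyloxy)-6-propylbenzoate
Product: 7 3-(tert-butyldimethylsilyloxy)-1-methoxy-1-(trimethylsilyloxy)buta-1,3-dien-2-yl 2,4-bis(benzyloxy)-6-propylbenzoate
Conditions: TMSCl (1.5 equiv), THF, −78 °C; LDA (1.1 equiv) added dropwise, −78 to 0 °C; pentane, filtration, used crude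
Reagents that add atoms: chlorotrimethylsilane, C[Si](C)(C)Cl
Why: γ-Deprotonation of the β-silyloxy enoate by LDA to the extended ester enolate and O-silylation, the standard second stage of a Chan-type 1,3-bis(silyloxy)diene preparation, run with the silyl chloride present from the start (internal quench) so that the lithium dienolate is short-lived.

Step 6
Reactants: 8 hex-2-ynoic acid
Product: 9 benzyl hex-2-ynoate
Conditions: BnBr, K2CO3, DMF, rt
Reagents that add atoms: benzyl bromide, BrCc1ccccc1
Why: SN2 alkylation of the potassium carboxylate (carboxylate esterification), which avoids carbodiimide/DMAP conditions that can add to the ynoate.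

Step 7
Reactants: 7 3-(tert-butyldimethylsilyloxy)-1-methoxy-1-(trimethylsilyloxy)buta-1,3-dien-2-yl 2,4-bis(benzyloxy)-6-propylbenzoate; 9 benzyl hex-2-ynoate
Product: 12 benzyl 3-{[2,4-bis(benzyloxy)-6-propylbenzoyl]oxy}-4-(tert-butyldimethylsilyloxy)-2-hydroxy-6-propylbenzoate, via cyclohexadiene cycloadduct 10 (not isolated), via aryl trimethylsilyl ether 11 (not isolated)
Conditions: 9 (3 equiv), PhMe (concentrated), sealed tube, 120 °C; then 0.5 M HCl, THF, 0 °C
Reagents that add atoms: none
Why: The electron-rich diene 7 and the ynoate 9 should combine in a thermal, normal-electron-demand Diels–Alder reaction that is concerted but asynchronous, the C5'–C6' bond (diene CH2 to the propyl-bearing β-carbon) running ahead of the C1'–C2' bond (ketene-acetal carbon to the ester-bearing α-carbon), and this single intermolecular [4+2] event closes the six-membered ring B as cyclohexa-1,4-diene 10. The silyl methyl ketal carbon of 10 is then expected to expel methanol and aromatize to aryl silyl ether 11, and the dilute acid work-up cleaves the aryl O–SiMe3 bond while sparing the O–SiMe2tBu ether, so 12 carries the three ring-B oxygens already differentiated as 2'-OH, 3'-O-aroyl and 4'-O-TBS. The closest known reaction type is the Diels–Alder/aromatization of 1-alkoxy-1,3-bis(silyloxy)buta-1,3-dienes and of 1,1-dialkoxy-3-silyloxybutadienes with 3-alkylpropiolates to give 6-alkyl-resorcylates; the 2-aroyloxy substituent is the new element here. No stereocentre is formed, and the ketene acetal geometry does not matter since its carbon ends up as aromatic C2'. The step needs regioselectivity, which the match of the large HOMO coefficient at the diene CH2 terminus with the large LUMO coefficient at the ynoate β-carbon should secure. It also needs the aroyl group to stay on O3', which the two ortho substituents of the benzoate (benzyloxy and propyl) and the absence of any free oxyanion should secure.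

Step 8
Reactants: 12 benzyl 3-{[2,4-bis(benzyloxy)-6-propylbenzoyl]oxy}-4-(tert-butyldimethylsilyloxy)-2-hydroxy-6-propylbenzoate
Product: 13 benzyl 3-{[2,4-bis(benzyloxy)-6-propylbenzoyl]oxy}-4-(tert-butyldimethylsilyloxy)-2-methoxy-6-propylbenzoate
Conditions: MeOH, PPh3, DIAD, THF, 0 °C to rt
Reagents that add atoms: methanol, CO
Why: Mitsunobu etherification of the acidic salicylate-type phenol with methanol under neutral conditions, in which the aryl silyl ether, the benzyl ester and the hindered aryl ester are not attacked and no carbonate base is present.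

Step 9
Reactants: 13 benzyl 3-{[2,4-bis(benzyloxy)-6-propylbenzoyl]oxy}-4-(tert-butyldimethylsilyloxy)-2-methoxy-6-propylbenzoate
Product: 14 benzyl 3-{[2,4-bis(benzyloxy)-6-propylbenzoyl]oxy}-4-hydroxy-2-methoxy-6-propylbenzoate
Conditions: TBAF (1.2 equiv), AcOH (1.2 equiv), THF, 0 °C
Reagents that add atoms: none
Why: Fluoride-mediated cleavage of the aryl silyl ether, buffered with acetic acid so that the liberated 4'-phenol is not left as a free phenoxide beside the 3'-ester.

Step 10
Reactants: 14 benzyl 3-{[2,4-bis(benzyloxy)-6-propylbenzoyl]oxy}-4-hydroxy-2-methoxy-6-propylbenzoate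
Product: 15 3-[(2,4-dihydroxy-6-propylbenzoyl)oxy]-4-hydroxy-2-methoxy-6-propylbenzoic acid (CNP0126444.0)
Conditions: H2 (1 atm), 10% Pd/C, EtOAc, rt
Reagents that add atoms: none
Why: Catalytic hydrogenolysis of the two benzyl ethers and the benzyl ester, which leaves the aryl ester, the methyl ether and both propyl groups untouched.

**Compound list**
1 | 2,4-dihydroxy-6-propylbenzoic acid (divarinic acid) | CCCc1cc(O)cc(O)c1C(=O)O | starting material
2 | benzyl 2,4-bis(benzyloxy)-6-propylbenzoate | CCCc1cc(OCc2ccccc2)cc(OCc2ccccc2)c1C(=O)OCc1ccccc1 | intermediate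
3 | 2,4-bis(benzyloxy)-6-propylbenzoic acid | CCCc1cc(OCc2ccccc2)cc(OCc2ccccc2)c1C(=O)O | intermediate
4 | methyl 2-chloro-3-oxobutanoate (racemic) | CC(=O)C(Cl)C(=O)OC | starting material
5 | 1-methoxy-1,3-dioxobutan-2-yl 2,4-bis(benzyloxy)-6-propylbenzoate (racemic) | CCCc1cc(OCc2ccccc2)cc(OCc2ccccc2)c1C(=O)OC(C(C)=O)C(=O)OC | intermediate
6 | 3-(tert-butyldimethylsilyloxy)-1-methoxy-1-oxobut-2-en-2-yl 2,4-bis(benzyloxy)-6-propylbenzoate (geometry open) | CCCc1cc(OCc2ccccc2)cc(OCc2ccccc2)c1C(=O)OC(C(=O)OC)=C(C)O[Si](C)(C)C(C)(C)C | intermediate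
7 | 3-(tert-butyldimethylsilyloxy)-1-methoxy-1-(trimethylsilyloxy)buta-1,3-dien-2-yl 2,4-bis(benzyloxy)-6-propylbenzoate (geometry open) | CCCc1cc(OCc2ccccc2)cc(OCc2ccccc2)c1C(=O)OC(C(=C)O[Si](C)(C)C(C)(C)C)=C(OC)O[Si](C)(C)C | intermediate
8 | hex-2-ynoic acid | CCCC#CC(=O)O | starting material
9 | benzyl hex-2-ynoate | CCCC#CC(=O)OCc1ccccc1 | intermediate
10 | benzyl 5-{[2,4-bis(benzyloxy)-6-propylbenzoyl]oxy}-4-(tert-butyldimethylsilyloxy)-6-methoxy-2-propyl-6-(trimethylsilyloxy)cyclohexa-1,4-diene-1-carboxylate (racemic, not isolated) | CCCC1=C(C(=O)OCc2ccccc2)C(OC)(O[Si](C)(C)C)C(OC(=O)c2c(CCC)cc(OCc3ccccc3)cc2OCc2ccccc2)=C(O[Si](C)(C)C(C)(C)C)C1 | intermediate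
11 | benzyl 3-{[2,4-bis(benzyloxy)-6-propylbenzoyl]oxy}-4-(tert-butyldimethylsilyloxy)-6-propyl-2-(trimethylsilyloxy)benzoate (not isolated) | CCCc1cc(O[Si](C)(C)C(C)(C)C)c(OC(=O)c2c(CCC)cc(OCc3ccccc3)cc2OCc2ccccc2)c(O[Si](C)(C)C)c1C(=O)OCc1ccccc1 | intermediate
12 | benzyl 3-{[2,4-bis(benzyloxy)-6-propylbenzoyl]oxy}-4-(tert-butyldimethylsilyloxy)-2-hydroxy-6-propylbenzoate | CCCc1cc(O[Si](C)(C)C(C)(C)C)c(OC(=O)c2c(CCC)cc(OCc3ccccc3)cc2OCc2ccccc2)c(O)c1C(=O)OCc1ccccc1 | intermediate
13 | benzyl 3-{[2,4-bis(benzyloxy)-6-propylbenzoyl]oxy}-4-(tert-butyldimethylsilyloxy)-2-methoxy-6-propylbenzoate | CCCc1cc(O[Si](C)(C)C(C)(C)C)c(OC(=O)c2c(CCC)cc(OCc3ccccc3)cc2OCc2ccccc2)c(OC)c1C(=O)OCc1ccccc1 | intermediate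
14 | benzyl 3-{[2,4-bis(benzyloxy)-6-propylbenzoyl]oxy}-4-hydroxy-2-methoxy-6-propylbenzoate | CCCc1cc(O)c(OC(=O)c2c(CCC)cc(OCc3ccccc3)cc2OCc2ccccc2)c(OC)c1C(=O)OCc1ccccc1 | intermediate
15 | 3-[(2,4-dihydroxy-6-propylbenzoyl)oxy]-4-hydroxy-2-methoxy-6-propylbenzoic acid | CCCc1cc(O)cc(O)c1C(=O)Oc1c(O)cc(CCC)c(C(=O)O)c1OC | target

**Step count and risks**
Total step count: 10. Longest linear sequence: 9 steps (steps 1–5 and 7–10, from divarinic acid); step 6 is a one-step branch.

Steps most likely to fail:

Step 7. The alkyl-substituted ynoate is a sluggish dienophile, so at the temperature required the diene may be used up by silyl transfer, hydrolysis or aroyl migration faster than it cycloadds. The fallback raises the activation of the dienophile by changing its oxidation level. It sets out from diene 7 and uses hex-2-ynal F1, obtained by MnO2 oxidation of commercial hex-2-yn-1-ol, in toluene at 20–60 °C. With the same orientation and the same dilute acid work-up this should give, by way of the cyclohexadiene cycloadduct F2 and the aryl trimethylsilyl ether F3, the salicylaldehyde F4. Pinnick oxidation (NaClO2, NaH2PO4, 2-methylbut-2-ene, t-BuOH/H2O) would then give the salicylic acid F5, and carboxylate-selective benzylation (BnBr, KHCO3, DMF, rt) comes back to the route at 12.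

Step 5. The lithium dienolate may pass the aroyl group from oxygen to carbon or to the neighbouring oxygen, or LDA may metalate the benzylic CH2 of the ortho-propyl group before O-silylation is complete. The fallback gives up the metal enolate and uses silyl triflate soft enolization, the method that turns dioxinones and silylated β-dicarbonyl compounds into silyloxy dienes. It sets out from 6 with TMSOTf and Et3N in Et2O at 0 °C, where the ester carbonyl is silylated first and the amine then removes a γ-proton, so no free dienolate is present. It comes back at 7 and passes through no new compound (entry F0).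

Step 8. The phenoxide formed in the Mitsunobu ion pair may shift the aroyl group from O3' to O2' through a five-membered tetrahedral intermediate before it is methylated, or the doubly ortho-substituted, hydrogen-bonded phenol may be alkylated too slowly. The fallback replaces the redox condensation by a Purdie methylation (MeI, Ag2O, CH2Cl2, rt, dark), the classical silver-assisted method for hydroxyl groups beside migration-prone esters, which needs no soluble base. It sets out from 12 and comes back at 13 without a new compound (entry F0).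

Further compounds
F1 | step 7 | hex-2-ynal | CCCC#CC=O
F2 | step 7 | 2-(tert-butyldimethylsilyloxy)-5-formyl-6-methoxy-4-propyl-6-(trimethylsilyloxy)cyclohexa-1,4-dien-1-yl 2,4-bis(benzyloxy)-6-propylbenzoate (racemic, not isolated) | CCCC1=C(C=O)C(OC)(O[Si](C)(C)C)C(OC(=O)c2c(CCC)cc(OCc3ccccc3)cc2OCc2ccccc2)=C(O[Si](C)(C)C(C)(C)C)C1
F3 | step 7 | 6-(tert-butyldimethylsilyloxy)-3-formyl-4-propyl-2-(trimethylsilyloxy)phenyl 2,4-bis(benzyloxy)-6-propylbenzoate (not isolated) | CCCc1cc(O[Si](C)(C)C(C)(C)C)c(OC(=O)c2c(CCC)cc(OCc3ccccc3)cc2OCc2ccccc2)c(O[Si](C)(C)C)c1C=O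
F4 | step 7 | 6-(tert-butyldimethylsilyloxy)-3-formyl-2-hydroxy-4-propylphenyl 2,4-bis(benzyloxy)-6-propylbenzoate | CCCc1cc(O[Si](C)(C)C(C)(C)C)c(OC(=O)c2c(CCC)cc(OCc3ccccc3)cc2OCc2ccccc2)c(O)c1C=O
F5 | step 7 | 3-{[2,4-bis(benzyloxy)-6-propylbenzoyl]oxy}-4-(tert-butyldimethylsilyloxy)-2-hydroxy-6-propylbenzoic acid | CCCc1cc(O[Si](C)(C)C(C)(C)C)c(OC(=O)c2c(CCC)cc(OCc3ccccc3)cc2OCc2ccccc2)c(O)c1C(=O)O
F0 | step 5 | none | none
F0 | step 8 | none | none
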